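## Structural features

The target is a diarylmethane: C6 of a 5-hydroxy-7-methoxy-2-methylchromone (benzene ring fused to a γ-pyranone) is joined through one CH2 group to C5 of an (R)-6,8-dihydroxy-3,7-dimethyl-3,4-dihydroisocoumarin (benzene ring fused to a δ-lactone). The lactone benzene ring is hexasubstituted and the chromone benzene ring keeps one hydrogen, at C8. The bridge carbon lies between C5–OH and C7–OMe on one side and between C4 and C6–OH on the other, so the link is tetra-ortho-substituted. The only stereocenter is C3 of the lactone, (R), bearing a methyl group; it has no stereogenic neighbour and is lost only if the C3–O bond is broken. Fragile elements are the lactone (hydroxide, boron halides at the alkyl C–O bond), the pyranone (nucleophiles, hydrogenation), three free phenols, and the doubly activated benzylic bridge (strong acid). The real difficulty is regiochemical: three phloroglucinol-type oxygens of the chromone ring must end as O1, free C5–OH and C7–OMe, the bridge must sit on C6 and not C8, and a crowded aryl–CH2 bond must be made late. The key step uses the fact that C4a (carrying the C4 carbonyl) and C8a (carrying O1) are adjacent, with C4a next to the oxygenated C5 and C8a next to C8–H. This is the pattern in which an oxygen nucleophile and an acyl electrophile add across a 3-alkoxyaryne, so O1 and C4 can come from one carboxylic acid and C2/C3 from its triple bond.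

## Logic of the disconnections

**23 ⇒ 22.** Cut: the O–CH3 bond at C5 of the chromone. The peri phenol is unmasked last because chelation to the C4 carbonyl distinguishes it from the C7 methyl ether that must stay. Gain: both chromone ring oxygens can be identical methyl ethers throughout, which preserves the symmetry of 1. Demand: the reagent must spare the C7 ether, the lactone and the bridge.

**22 ⇒ 12 + 21.** Cut: the bond between the bridge CH2 and C5 of the lactone ring. C5 is the only unsubstituted carbon of 21 and is ortho and para to free hydroxyls, while the bridge carbon on 12 is flanked by two methoxy groups and can be ionised. Gain: two fragments of similar size, one ring system each. Demand: ionisation of the benzylic ether under acid that the lactone and pyranone tolerate, and C- over O-alkylation.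

**12 ⇒ 8 + 9 (key step).** Cut: C8a–O1, C4a–C4 and O1–C2. An aryne across C8a/C4a takes oxygen at C8a and the acyl carbon at C4a from 9, and the resulting ynone closes the pyranone. Gain: the whole heterocycle in one operation, with regiochemistry set by the C5 methoxy group. Demand: the acyl shift must outrun protonation and the closure must be 6-endo. In 8 and 12 the benzylic oxygen is a methyl ether rather than an ester. The phenoxide formed at C8a during this step is para to the benzylic carbon, and an acyloxy group there could leave by 1,6-elimination to a para-quinone methide at 125 °C. Methoxide cannot, and the ether also needs no protection or deprotection step.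

**8 ⇒ 4.** Cut: the C–Si bond and the O–S bond. An ortho-bromophenol is converted by O-silylation, bromine–lithium exchange, retro-Brook shift and triflation. Gain: a simple bromophenol. Demand: low temperature, and a benzylic group inert to n-BuLi and to the para phenoxide.

**4 ⇒ 2 ⇒ 1.** Cut: the benzylic O–CH3 and C–H bonds (back to the aldehyde) and the C–Br bond. The mirror plane of 1 through C1 and C4 makes the two positions ortho to the hydroxyl identical, so bromination is unambiguous and fixes the future C6. Demand: monobromination, and capture of the benzylic cation by methanol faster than self-alkylation.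

**21 ⇒ 20.** Cut: two aryl O–CH3 bonds. Methyl ethers are the phenol protection that survives the two organolithium steps. They are removed before the coupling, because afterwards the C7 methyl ether of the chromone must survive. Demand: the lactone C3–O bond must stay intact.

**20 ⇒ 16 + 17.** Cut: C4a–C4 and O2–C1. Amide-directed lithiation makes C4a nucleophilic, opening of 17 at its CH2 forms C4a–C4, and intramolecular acyl transfer closes the lactone. Gain: C3 is bought with its configuration. Demand: lithiation ortho to the amide, and attack at the terminal epoxide carbon.

**16 ⇒ 13 + 14.** Cut: the aryl–carbonyl bond. Methoxy-directed lithiation of 13 and acylation with 14; both are commercial.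

## Other disconnections considered

Alternative 1: The lactone ring is cut at C3–C4 and O2–C1. A bifunctional cinchona squaramide would add the enol of the anhydride 6,8-bis(benzyloxy)-7-methyl-1H-isochromene-1,3(4H)-dione A1 to acetaldehyde A2. The aldolate would acylate itself on the aryl-bound carbonyl to give the acid A3 with C3 as (R), and decarboxylation would leave the dibenzyl lactone A4, which would replace 21 in step 8.
- In favour: both ring bonds and the stereocenter come from one catalytic step, and no organolithium is needed.
- Better than the chosen plan: the benzyl ethers of A4 would fall in the same operation as the peri methyl ether, so step 7 disappears, and a protected nucleophile excludes O-alkylation in the coupling.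
- Against: A2 is volatile and enolisable and tends to self-condense under amine catalysis, the enantiopurity would rest on a catalyst–substrate match, A1 needs several steps from a simple benzoate, and the C4 carboxyl must be removed thermally.
- Comparison: it delivers the same lactone with the same free C5 and touches only the lactone arm, so it is equally compatible with 12. The chosen plan carries less stereochemical risk, since no bond to C3 is made or broken after 17 is bought. The way to A4 is expected to be longer than the three steps to 21.

Alternative 2: Both aryl–carbon bonds of the lactone ring, C4a–C4 and C8a–C1, are cut. The aryne 3,5-bis(benzyloxy)-4-methylbenzyne A5, generated by halogen–lithium exchange, would undergo [2+2] cycloaddition with the chiral-pool ketene silyl acetal A6. Acetal hydrolysis would give the benzocyclobutenone A7; after desilylation the alkoxide would add to the ring ketone and cleavage of the strained C–C bond would expand the ring to A4.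
- Equal to the chosen plan: the alkoxy group steers the nucleophilic carbon to the remote aryne carbon by the same polarity argument as in step 4, and C3 comes from the chiral pool.
- Better than the chosen plan: A4 again allows one global deprotection.
- Against: the aryne precursor requires a desymmetrised, differentially functionalised arene and so several steps, the enolate behind A6 can lose silyloxide by β-elimination, an alkyllithium must work beside benzyl ethers, and the ring expansion must break the right bond.
- Comparison: it reaches the same lactone, but spends the aryne on the simpler heterocycle, whereas the chosen plan uses it where three different ring oxygens must be told apart. It is expected to be clearly longer than steps 5 to 7.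

Alternative 3: The benzene ring of the lactone half is itself cut, at C8a–C4a, to an open chain. A tertiary amine would convert the diketo-dioxinone A8 into its dienolate, whose α-carbon (the future C8a) would add to the ketone that becomes C4a. Loss of water and enolisation of the C6 ketone would aromatise the ring to the benzodioxinone A9, in which the acetonide masks C1 and the C8 oxygen.
- Better than the chosen plan: the substitution pattern of the hexasubstituted ring is written into the chain and the bridge is installed before the arene exists, so the crowded Friedel–Crafts coupling of step 8 is avoided.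
- Equal: C3 is again bought, and the conditions are mild.
- Against: A8 is a long, enolisation-prone chain that needs several regiocontrolled C-acylations and C-alkylations in a linear sequence. A9 carries a symmetric trioxygenated ring, so the whole pyranone would still have to be built late, including differentiation of two equivalent methoxy groups, and the lactone must still be released from the dioxinone.
- Comparison: the chosen plan settles the chromone regiochemistry in one aryne step from a symmetric precursor, whereas the alternative postpones it. Both mechanisms (polar aldol–dehydration, aryne insertion) are sound in principle. The alternative is largely linear and expected to be considerably longer than nine steps.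

Key step: step 4

Remark on the chemistry: the aryne precursor 8 and the chromone 12 carry the benzylic oxygen as a methyl ether; the positions of silicon, triflate, both ring methoxy groups and the benzylic carbon, and every bond formed in the key step, are those the target demands.

Step 1
Reactants: 1 4-hydroxy-2,6-dimethoxybenzaldehyde
Product: 2 3-bromo-4-hydroxy-2,6-dimethoxybenzaldehyde
Conditions: NBS (1.0 equiv), MeCN, 0 °C → rt
Reagents that add atoms: N-bromosuccinimide, O=C1CCC(=O)N1Br
Why: Electrophilic aromatic bromination; C3 and C5 are equivalent by symmetry and activated by the ortho hydroxyl and the ortho/para methoxy groups, and the formyl group and the first bromine slow a second substitution, so one equivalent should stop at the monobromide.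

Step 2
Reactants: 2 3-bromo-4-hydroxy-2,6-dimethoxybenzaldehyde
Product: 4 2-bromo-3,5-dimethoxy-4-(methoxymethyl)phenol, via benzylic alcohol 3 (not isolated)
Conditions: NaBH4, MeOH, 0 °C; then TsOH·H2O (to pH ≈ 2), MeOH, 0 °C → rt; NaHCO3
Reagents that add atoms: methanol, CO
Why: Hydride reduction of the aldehyde, then acid-catalysed SN1 etherification in which the benzylic cation, stabilised by the para hydroxyl and two ortho methoxy groups, is captured by the solvent present in vast excess; the bromine tempers the ring against self-alkylation.

Step 3
Reactants: 4 2-bromo-3,5-dimethoxy-4-(methoxymethyl)phenol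
Product: 8 3,5-dimethoxy-4-(methoxymethyl)-2-(trimethylsilyl)phenyl trifluoromethanesulfonate, via aryl silyl ether 5 (not isolated), via aryllithium 6 (not isolated), via lithium phenoxide 7 (not isolated)
Conditions: HMDS, THF, 65 °C, then evaporation; n-BuLi, THF, −100 → −78 °C; Tf2O, −100 → −78 °C; cold aq. NaHCO3
Reagents that add atoms: hexamethyldisilazane, C[Si](C)(C)N[Si](C)(C)C; trifluoromethanesulfonic anhydride, O=S(=O)(OS(=O)(=O)C(F)(F)F)C(F)(F)F
Why: O-silylation, bromine–lithium exchange and 1,3 O→C silyl migration (retro-Brook rearrangement) put silicon on the former C–Br carbon and leave a lithium phenoxide that is triflated cold, the standard one-flask route from ortho-bromophenols to ortho-silylaryl triflates; the benzylic methyl ether is inert to n-BuLi at this temperature and offers no leaving group to the para phenoxide.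

Step 4
Reactants: 8 3,5-dimethoxy-4-(methoxymethyl)-2-(trimethylsilyl)phenyl trifluoromethanesulfonate; 9 but-2-ynoic acid
Product: 12 5,7-dimethoxy-6-(methoxymethyl)-2-methyl-4H-chromen-4-one, via aryne 10 (not isolated), via hydroxyaryl ynone 11 (not isolated)
Conditions: 8 (1.3 equiv), 9 (1.0 equiv), CsF (4 equiv), THF, 125 °C, sealed tube
Reagents that add atoms: none
Why: Fluoride attacks silicon of 8 and the aryl anion expels triflate to give aryne 10, whose triple bond spans the future C8a and C4a. The C5 methoxy group next to C4a withdraws inductively, so the oxygen of cesium but-2-ynoate adds to the remote, unhindered C8a (next to C8–H) and the negative charge develops at C4a. That aryl anion attacks the adjacent ester carbonyl through a four-membered transition state, and opening of the adduct gives the cesium phenoxide of ynone 11, a net insertion of the aryne into the acyl C–O bond. The closest known reaction type is the fluoride-induced aryne insertion into carboxylic acids, which gives ortho-hydroxyaryl ketones, chromanones from alkenoic acids and flavones from arylpropiolic acids. The phenoxide then closes the pyranone ring by 6-endo-dig oxa-Michael addition to the ynone, and the vinyl anion is protonated at C3; no stereocenter is formed. The step needs regioselective addition to the aryne, acyl migration faster than protonation of the aryl anion, and 6-endo rather than 5-exo closure. These should be secured, in turn, by the C5 methoxy group and the free C8 side, by the aprotic medium at 125 °C with the acid as limiting reagent, and by the naked phenoxide facing a strongly polarised ynone. The benzylic methyl ether is inert to fluoride and cannot leave by 1,6-elimination from the para phenoxide.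

Step 5
Reactants: 13 2,6-dimethoxytoluene (1,3-dimethoxy-2-methylbenzene); 14 N,N-diethylcarbamoyl chloride
Product: 16 N,N-diethyl-2,4-dimethoxy-3-methylbenzamide, via aryllithium 15 (not isolated)
Conditions: n-BuLi, TMEDA, Et2O, 0 °C → rt; then 14, −78 °C → rt
Reagents that add atoms: none
Why: Methoxy-directed ortho-lithiation at C3 (C3 and C5 are equivalent) followed by acylation of the aryllithium with the carbamoyl chloride; the tertiary amide formed resists a second addition at low temperature.

Step 6
Reactants: 16 N,N-diethyl-2,4-dimethoxy-3-methylbenzamide; 17 (R)-propylene oxide, (2R)-2-methyloxirane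
Product: 20 (3R)-6,8-dimethoxy-3,7-dimethyl-3,4-dihydro-1H-isochromen-1-one, via ortho-lithiated amide 18 (not isolated), via hydroxy amide 19 (not isolated)
Conditions: s-BuLi, TMEDA, THF, −78 °C; 17, BF3·OEt2, −78 °C; aq. NH4Cl; then TsOH·H2O (1.5 equiv), PhMe, 110 °C
Reagents that add atoms: none
Why: Directed ortho-metalation at C6, the only position ortho to the amide (the strongest director present), then BF3-assisted SN2 opening of the epoxide at its CH2 carbon and acid-promoted lactonisation with loss of diethylamine. The stereocenter is that of 17: no bond to it is made or broken, and the descriptor stays (R) because the priorities O > CH2 > CH3 are unchanged.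

Step 7
Reactants: 20 (3R)-6,8-dimethoxy-3,7-dimethyl-3,4-dihydro-1H-isochromen-1-one
Product: 21 (3R)-6,8-dihydroxy-3,7-dimethyl-3,4-dihydro-1H-isochromen-1-one
Conditions: BBr3 (3 equiv), CH2Cl2, −78 → 0 °C; H2O
Reagents that add atoms: none
Why: Aryl methyl ether cleavage by BBr3 (bromide attacks the methyl group of the boron-bound ether); the C8 ether is activated by chelation with the lactone carbonyl, and keeping the mixture cold limits attack at the secondary C3–O bond, so C3 is untouched.

Step 8
Reactants: 12 5,7-dimethoxy-6-(methoxymethyl)-2-methyl-4H-chromen-4-one; 21 (3R)-6,8-dihydroxy-3,7-dimethyl-3,4-dihydro-1H-isochromen-1-one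
Product: 22 (3R)-5-[(5,7-dimethoxy-2-methyl-4-oxo-4H-chromen-6-yl)methyl]-6,8-dihydroxy-3,7-dimethyl-3,4-dihydro-1H-isochromen-1-one
Conditions: BF3·OEt2 (3 equiv), CH2Cl2–1,4-dioxane, 0 °C → rt
Reagents that add atoms: none
Why: Friedel–Crafts benzylation: BF3 ionises the benzylic methyl ether of 12 to a cation stabilised by two ortho methoxy groups and the para ring oxygen, and C5 of 21, the only unsubstituted ring carbon and ortho/para to the two hydroxyls, captures it. Any O-benzyl ether formed at O6 is itself acid-labile and should revert to the cation, so the C-alkylated product should accumulate.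

Step 9
Reactants: 22 (3R)-5-[(5,7-dimethoxy-2-methyl-4-oxo-4H-chromen-6-yl)methyl]-6,8-dihydroxy-3,7-dimethyl-3,4-dihydro-1H-isochromen-1-one
Product: 23 (3R)-6,8-dihydroxy-5-[(5-hydroxy-7-methoxy-2-methyl-4-oxo-4H-chromen-6-yl)methyl]-3,7-dimethyl-3,4-dihydro-1H-isochromen-1-one
Conditions: BCl3 (4 equiv), CH2Cl2, −78 → 0 °C; H2O
Reagents that add atoms: none
Why: Chelation-controlled demethylation: BCl3 bridges the C4 carbonyl and the peri C5 methoxy group in a six-membered chelate and chloride removes that methyl group, while the C7 methyl ether (no chelate), the lactone and C3 should be left alone.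

## Compound list

1 | 4-hydroxy-2,6-dimethoxybenzaldehyde | COc1cc(O)cc(OC)c1C=O | starting material
2 | 3-bromo-4-hydroxy-2,6-dimethoxybenzaldehyde | COc1cc(O)c(Br)c(OC)c1C=O | intermediate
3 | 2-bromo-4-(hydroxymethyl)-3,5-dimethoxyphenol | COc1cc(O)c(Br)c(OC)c1CO | intermediate
4 | 2-bromo-3,5-dimethoxy-4-(methoxymethyl)phenol | COCc1c(OC)cc(O)c(Br)c1OC | intermediate
5 | [2-bromo-3,5-dimethoxy-4-(methoxymethyl)phenoxy]trimethylsilane | COCc1c(OC)cc(O[Si](C)(C)C)c(Br)c1OC | intermediate
6 | [2,4-dimethoxy-3-(methoxymethyl)-6-(trimethylsilyloxy)phenyl]lithium | COCc1c(OC)cc(O[Si](C)(C)C)c([Li])c1OC | intermediate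
7 | lithium 3,5-dimethoxy-4-(methoxymethyl)-2-(trimethylsilyl)phenoxide | COCc1c(OC)cc([O-])c([Si](C)(C)C)c1OC.[Li+] | intermediate
8 | 3,5-dimethoxy-4-(methoxymethyl)-2-(trimethylsilyl)phenyl trifluoromethanesulfonate | COCc1c(OC)cc(OS(=O)(=O)C(F)(F)F)c([Si](C)(C)C)c1OC | intermediate
9 | but-2-ynoic acid | CC#CC(=O)O | starting material
10 | 3,5-dimethoxy-4-(methoxymethyl)benzyne (1,2-didehydro-3,5-dimethoxy-4-(methoxymethyl)benzene) | COCC1=C(OC)C#CC=C1OC | intermediate
11 | 1-[6-hydroxy-2,4-dimethoxy-3-(methoxymethyl)phenyl]but-2-yn-1-one (present as its cesium phenoxide) | CC#CC(=O)c1c(O)cc(OC)c(COC)c1OC | intermediate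
12 | 5,7-dimethoxy-6-(methoxymethyl)-2-methyl-4H-chromen-4-one | COCc1c(OC)cc2oc(C)cc(=O)c2c1OC | intermediate
13 | 2,6-dimethoxytoluene (1,3-dimethoxy-2-methylbenzene) | COc1cccc(OC)c1C | starting material
14 | N,N-diethylcarbamoyl chloride | CCN(CC)C(=O)Cl | starting material
15 | (2,4-dimethoxy-3-methylphenyl)lithium | [Li]c1ccc(OC)c(C)c1OC | intermediate
16 | N,N-diethyl-2,4-dimethoxy-3-methylbenzamide | CCN(CC)C(=O)c1ccc(OC)c(C)c1OC | intermediate
17 | (R)-propylene oxide, (2R)-2-methyloxirane | C[C@@H]1CO1 | starting material
18 | [2-(diethylcarbamoyl)-3,5-dimethoxy-4-methylphenyl]lithium | CCN(CC)C(=O)c1c([Li])cc(OC)c(C)c1OC | intermediate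
19 | N,N-diethyl-2-[(2R)-2-hydroxypropyl]-4,6-dimethoxy-5-methylbenzamide | CCN(CC)C(=O)c1c(C[C@@H](C)O)cc(OC)c(C)c1OC | intermediate
20 | (3R)-6,8-dimethoxy-3,7-dimethyl-3,4-dihydro-1H-isochromen-1-one | COc1cc2C[C@@H](C)OC(=O)c2c(OC)c1C | intermediate
21 | (3R)-6,8-dihydroxy-3,7-dimethyl-3,4-dihydro-1H-isochromen-1-one | Cc1c(O)cc2C[C@@H](C)OC(=O)c2c1O | intermediate
22 | (3R)-5-[(5,7-dimethoxy-2-methyl-4-oxo-4H-chromen-6-yl)methyl]-6,8-dihydroxy-3,7-dimethyl-3,4-dihydro-1H-isochromen-1-one | COc1cc2oc(C)cc(=O)c2c(OC)c1Cc1c(O)c(C)c(O)c2c1C[C@@H](C)OC2=O | intermediate
23 | (3R)-6,8-dihydroxy-5-[(5-hydroxy-7-methoxy-2-methyl-4-oxo-4H-chromen-6-yl)methyl]-3,7-dimethyl-3,4-dihydro-1H-isochromen-1-one (CNP0180307.1) | COc1cc2oc(C)cc(=O)c2c(O)c1Cc1c(O)c(C)c(O)c2c1C[C@@H](C)OC2=O | target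

## Step count and least certain steps

Total: 9 steps. Longest linear sequence: 6 steps (steps 1, 2, 3, 4, 8, 9); the lactone arm (steps 5, 6, 7) joins at step 8.

**Step 4 (key step).** The most likely failure is protonation of the aryl anion at C4a before it reaches the ester carbonyl, which ends in O-arylation of the acid instead of insertion. The anion is crowded (methoxy on one side, the new ester on the other) and bifluoride is a proton source. Less likely are 5-exo closure of the phenoxide and fluoride- or carboxylate-induced oligomerisation of the butynoate at 125 °C.
Fallback, from 4 back to 12 without an aryne: 9 is condensed with N,O-dimethylhydroxylamine (carbodiimide coupling) to N-methoxy-N-methylbut-2-ynamide F1. Compound 4 is treated with n-BuLi (2.2 equiv, THF, −78 °C) to give lithium 2-lithio-3,5-dimethoxy-4-(methoxymethyl)phenoxide F2, which is acylated by F1 to ynone 11, this time isolated. Et2NH in EtOH adds to the triple bond to give the enaminone (2E)-3-(diethylamino)-1-[6-hydroxy-2,4-dimethoxy-3-(methoxymethyl)phenyl]but-2-en-1-one F3, which closes to 12 with loss of the amine; this closure can only be 6-endo.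

**Step 8.** Ionisation of the benzylic ether may be too slow once BF3 is bound to the pyranone carbonyl, which drains the donor ability of both methoxy groups. O-alkylation at O6 of 21, self-alkylation of 12 at its C8, and acid cleavage of the newly formed bridge are the competing processes.
Fallback, from 12 and 21 directly to 23 through an ortho-quinone methide under base instead of a cation under acid: excess BCl3 (CH2Cl2, −78 → 0 °C) removes the peri methyl group of 12 and converts the benzylic ether into the chloride, giving 6-(chloromethyl)-5-hydroxy-7-methoxy-2-methyl-4H-chromen-4-one F4. With NaHCO3 or i-Pr2NEt in MeCN, F4 loses HCl to give 7-methoxy-2-methyl-6-methylidene-4H-chromene-4,5(6H)-dione F5, and the phenoxide of 21 adds through C5 in a conjugate addition that restores the aromatic ring. The route is rejoined at 23; 22 and step 9 are bypassed.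

**Step 6.** The hindered ortho-lithiated amide may open the epoxide slowly, so that BF3-induced polymerisation of the epoxide or self-condensation of the aryllithium on warming takes over. Lactonisation of the doubly ortho-substituted amide may also be sluggish.
Fallback, from 13 back to 20 by carboxylate-directed C–H alkylation: aryllithium 15 (made as in step 5) is quenched with CO2 to give 2,4-dimethoxy-3-methylbenzoic acid F6. F6 and 17 with catalytic Pd(OAc)2, an N-acetyl amino acid ligand and KOAc in hexafluoroisopropanol should undergo ortho-palladation by divalent palladium at C6, SN2-type opening of the epoxide at its CH2 carbon, and lactonisation to 20, again without touching the stereocenter.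

**Step 2.** Under acid, the quinone-methide-like cation may alkylate the free ring position of a second molecule instead of being trapped by methanol, and prolonged acid exposure favours this irreversible oligomerisation.
Fallback, from 3 back to 8 with the ether made under neutral conditions after the phenol is triflated: 3 is isolated after a neutral work-up of the reduction and silylated with HMDS to [2-bromo-3,5-dimethoxy-4-[(trimethylsilyloxy)methyl]phenoxy]trimethylsilane F7. The sequence of step 3 (n-BuLi, then Tf2O) gives 3,5-dimethoxy-2-(trimethylsilyl)-4-[(trimethylsilyloxy)methyl]phenyl trifluoromethanesulfonate F8. Aqueous citric acid in MeOH cleaves only the O–Si bond to give 4-(hydroxymethyl)-3,5-dimethoxy-2-(trimethylsilyl)phenyl trifluoromethanesulfonate F9, and MeI with Ag2O methylates the alcohol to 8.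

## Further compounds

F1 | step 4 | N-methoxy-N-methylbut-2-ynamide | CC#CC(=O)N(C)OC
F2 | step 4 | lithium 2-lithio-3,5-dimethoxy-4-(methoxymethyl)phenoxide | [Li]c1c([O-])cc(OC)c(COC)c1OC.[Li+]
F3 | step 4 | (2E)-3-(diethylamino)-1-[6-hydroxy-2,4-dimethoxy-3-(methoxymethyl)phenyl]but-2-en-1-one | CCN(CC)/C(C)=C/C(=O)c1c(O)cc(OC)c(COC)c1OC
F4 | step 8 | 6-(chloromethyl)-5-hydroxy-7-methoxy-2-methyl-4H-chromen-4-one | COc1cc2oc(C)cc(=O)c2c(O)c1CCl
F5 | step 8 | 7-methoxy-2-methyl-6-methylidene-4H-chromene-4,5(6H)-dione | C=C1C(=O)C2=C(OC(C)=CC2=O)C=C1OC
F6 | step 6 | 2,4-dimethoxy-3-methylbenzoic acid | COc1ccc(C(=O)O)c(OC)c1C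
F7 | step 2 | [2-bromo-3,5-dimethoxy-4-[(trimethylsilyloxy)methyl]phenoxy]trimethylsilane | COc1cc(O[Si](C)(C)C)c(Br)c(OC)c1CO[Si](C)(C)C
F8 | step 2 | 3,5-dimethoxy-2-(trimethylsilyl)-4-[(trimethylsilyloxy)methyl]phenyl trifluoromethanesulfonate | COc1cc(OS(=O)(=O)C(F)(F)F)c([Si](C)(C)C)c(OC)c1CO[Si](C)(C)C
F9 | step 2 | 4-(hydroxymethyl)-3,5-dimethoxy-2-(trimethylsilyl)phenyl trifluoromethanesulfonate | COc1cc(OS(=O)(=O)C(F)(F)F)c([Si](C)(C)C)c(OC)c1CO
A1 | alternative 1 | 6,8-bis(benzyloxy)-7-methyl-1H-isochromene-1,3(4H)-dione | O=C1Cc2cc(OCc3ccccc3)c(C)c(OCc3ccccc3)c2C(=O)O1
A2 | alternative 1 | acetaldehyde | CC=O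
A3 | alternative 1 | (3R)-6,8-bis(benzyloxy)-3,7-dimethyl-1-oxoisochromane-4-carboxylic acid (C4 epimers as formed) | C[C@@H]1C(C(=O)O)c2cc(OCc3ccccc3)c(C)c(OCc3ccccc3)c2C(=O)O1
A4 | alternative 1 | (3R)-6,8-bis(benzyloxy)-3,7-dimethyl-3,4-dihydro-1H-isochromen-1-one | C[C@@H]1Cc2cc(OCc3ccccc3)c(C)c(OCc3ccccc3)c2C(=O)O1
A5 | alternative 2 | 3,5-bis(benzyloxy)-4-methylbenzyne | CC1=C(OCc2ccccc2)C#CC=C1OCc1ccccc1
A6 | alternative 2 | tert-butyl{[(2R)-4-methoxy-4-(trimethylsilyloxy)but-3-en-2-yl]oxy}dimethylsilane | C[C@@H](O[Si](C)(C)C(C)(C)C)C=C(OC)O[Si](C)(C)C
A7 | alternative 2 | 3,5-bis(benzyloxy)-8-[(1R)-1-(tert-butyldimethylsilyloxy)ethyl]-4-methylbicyclo[4.2.0]octa-1,3,5-trien-7-one (ring carbon epimers as formed) | C[C@@H](O[Si](C)(C)C(C)(C)C)C1C(=O)c2c(OCc3ccccc3)c(C)c(OCc3ccccc3)cc21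
A8 | alternative 3 | 6-[(7R)-4-{[4-(benzyloxy)-2,6-dimethoxyphenyl]methyl}-7-(tert-butyldimethylsilyloxy)-3,5-dioxooctan-2-yl]-2,2-dimethyl-4H-1,3-dioxin-4-one | CC1(C)OC(=O)C=C(O1)C(C)C(=O)C(Cc1c(OC)cc(OCc2ccccc2)cc1OC)C(=O)C[C@@H](C)O[Si](C)(C)C(C)(C)C
A9 | alternative 3 | 6-{[4-(benzyloxy)-2,6-dimethoxyphenyl]methyl}-5-[(2R)-2-(tert-butyldimethylsilyloxy)propyl]-7-hydroxy-2,2,8-trimethyl-4H-1,3-benzodioxin-4-one | CC1(C)OC(=O)c2c(O1)c(C)c(O)c(Cc1c(OC)cc(OCc3ccccc3)cc1OC)c2C[C@@H](C)O[Si](C)(C)C(C)(C)C
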